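The numbering is that of germacrane. The hemiketal carbon C1 and the enol-lactone carbon C6 are both masked ketones and face each other 1,6 across the ten-membered carbocycle. This ring is therefore read as a bicyclo[4.4.0]dec-1(6)-ene whose shared C1=C6 bond has been cut. Ozonolysis of that bond merges rings A and B into the cyclodecane. In the same flask the C4 hydroxyl closes the oxolane on C1 while the C12 acid shelters C6. The precursor is a 1(6)-octalin bearing the C4 tertiary alcohol, C10 and C13 acetates, a silylated C8 alcohol and a C7=C11 alkylidene whose carboxyl lies cis to C6. All its stereocentres are in place before any medium ring exists.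

Key step: step 14

Assumption: (S,S)-QuinoxP* and (−)-Ipc2BCl are taken to be the antipodes that deliver 4R and 8R; if the sense of induction is the reverse, the mirror-image ligand or borane is used and nothing else changes.

Step 1
Reactants: 1 3-methylcyclohex-2-en-1-one
Product: 3 (R)-3-hydroxy-3-methylcyclohexan-1-one, via bis-boryl enolate 2 (not isolated)
Conditions: [Cu(MeCN)4]PF6 (5 mol %), (S,S)-QuinoxP* (6 mol %), LiOtBu (10 mol %), B2pin2, DMSO, rt; then THF, H2O, NaBO3·4H2O, 0 °C to rt
Reagents that add atoms: bis(pinacolato)diboron, CC1(C)OB(OC1(C)C)B1OC(C)(C)C(C)(C)O1 (boryl groups of 2); sodium perborate NaBO3·4H2O, [Na+].[Na+].O[B-]1(O)OO[B-](O)(O)OO1 (oxygen on C4)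
Why: Enantioselective copper-catalysed conjugate borylation of a β-substituted cyclic enone lets the C2-symmetric bisphosphine choose the enone face and thereby sets C4, and perborate oxidation of the tertiary C–B bond goes with retention in a medium too mild to trigger retro-aldol racemisation or dehydration of the β-hydroxy ketone.

Step 2
Reactants: 3 (R)-3-hydroxy-3-methylcyclohexan-1-one
Product: 4 (R)-3-methyl-3-(triethylsilyloxy)cyclohexan-1-one
Conditions: Et3SiOTf, 2,6-lutidine, CH2Cl2, −78 to −20 °C
Reagents that add atoms: triethylsilyl triflate, CC[Si](CC)(CC)OS(=O)(=O)C(F)(F)F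
Why: Standard O-silylation with a silyl triflate and a hindered pyridine reaches the tertiary hydroxyl at low temperature, leaves C4 untouched and removes the free β-hydroxy ketone motif whose retro-aldol opening would erode the configuration in the enolate steps that follow.

Step 3
Reactants: 4 (R)-3-methyl-3-(triethylsilyloxy)cyclohexan-1-one
Product: 6 (5R)-2-(1-hydroxyethyl)-5-methyl-5-(triethylsilyloxy)cyclohexan-1-one, via lithium enolate 5 (not isolated)
Conditions: LiN(iPr)2, THF, −78 °C; MeCHO, −78 °C; AcOH in THF, −78 °C
Reagents that add atoms: acetaldehyde, CC=O; lithium diisopropylamide, [Li]N(C(C)C)C(C)C (lithium of 5)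
Why: Kinetic deprotonation by the bulky amide occurs at the CH2 remote from quaternary C4 because the other α-CH2 is neopentyl-like, the directed aldol addition to acetaldehyde then forms the C1–C10 bond, and the two new stereocentres are irrelevant since steps 4 and 5 flatten both.

Step 4
Reactants: 6 (5R)-2-(1-hydroxyethyl)-5-methyl-5-(triethylsilyloxy)cyclohexan-1-one
Product: 7 (5R)-2-acetyl-5-methyl-5-(triethylsilyloxy)cyclohexan-1-one
Conditions: Dess–Martin periodinane, CH2Cl2, 0 °C to rt
Reagents that add atoms: none
Why: Dess–Martin oxidation converts β-hydroxy ketones into 1,3-diketones under nearly neutral conditions that neither cleave the silyl ether nor provoke β-elimination.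

Step 5
Reactants: 7 (5R)-2-acetyl-5-methyl-5-(triethylsilyloxy)cyclohexan-1-one
Product: 8 (5R)-2-acetyl-5-methyl-5-(triethylsilyloxy)cyclohex-1-en-1-yl triflate
Conditions: Tf2O, iPr2NEt, CH2Cl2, −78 °C
Reagents that add atoms: triflic anhydride, O=S(=O)(OS(=O)(=O)C(F)(F)F)C(F)(F)F
Why: Enol triflate formation from a 1,3-diketone follows the preferred enol, which for 2-acylcyclohexanones has the endocyclic double bond, so sulfonylation falls on the ring oxygen (C6) as it does for 2-acetylcyclohexanone itself and leaves the acetyl group (C10 and C9) free.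

Step 6
Reactants: 9 but-2-yne-1,4-diol
Product: 10 4-(triethylsilyloxy)but-2-yn-1-ol
Conditions: Et3SiCl (1 equiv), imidazole, 9 (3 equiv), DMF, 0 °C
Reagents that add atoms: chlorotriethylsilane, CC[Si](Cl)(CC)CC
Why: Statistical monosilylation with the cheap symmetrical diol in excess favours the mono ether, and the surplus diol is removed by an aqueous wash.

Step 7
Reactants: 10 4-(triethylsilyloxy)but-2-yn-1-ol
Product: 11 4-(triethylsilyloxy)but-2-ynal
Conditions: activated MnO2, CH2Cl2, rt
Reagents that add atoms: none
Why: Activated MnO2 is a neutral heterogeneous oxidant selective for propargylic alcohols and stops at the ynal without touching the silyl ether.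

Step 8
Reactants: 8 (5R)-2-acetyl-5-methyl-5-(triethylsilyloxy)cyclohex-1-en-1-yl triflate; 11 4-(triethylsilyloxy)but-2-ynal
Product: 14 (8R)-β-hydroxy ynyl ketone on the ring A triflate, via boron enolate 12 (not isolated), via boron aldolate 13 (not isolated)
Conditions: (−)-Ipc2BCl, Et3N, Et2O, 0 °C; 11, −78 to −25 °C; H2O2, MeOH, pH 7 buffer, 0 °C
Reagents that add atoms: (−)-B-chlorodiisopinocampheylborane, ClB([C@@H]1C[C@@H]2C[C@H]([C@H]1C)C2(C)C)[C@@H]1C[C@@H]2C[C@H]([C@H]1C)C2(C)C (boron group of 12 and 13)
Why: In this reagent-controlled boron aldol reaction of a methyl ketone, Ipc2BCl and Et3N enolise the acetyl CH3 just as they do in β-halovinyl methyl ketones, the isopinocampheyl groups direct attack to the Re face of the ynal and set C8 as R, and because C4 is already fixed the minor C8 epimer is a diastereomer that chromatography removes here or after ring closure.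

Step 9
Reactants: 14 (8R)-β-hydroxy ynyl ketone on the ring A triflate
Product: 15 C8 tert-butyldimethylsilyl ether of 14
Conditions: TBSOTf, 2,6-lutidine, CH2Cl2, −78 °C
Reagents that add atoms: tert-butyldimethylsilyl triflate, CC(C)(C)[Si](C)(C)OS(=O)(=O)C(F)(F)F
Why: Immediate O-silylation under non-nucleophilic conditions caps the C8 hydroxyl before it can displace the triflate by conjugate addition–elimination to a dihydropyranone, and it installs the bulky group that later steers the addition at C10.

Step 10
Reactants: 15 C8 tert-butyldimethylsilyl ether of 14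
Product: 16 octalin dienone acid (4R 8R; C12 carboxyl cis to C6)
Conditions: PdCl2(PPh3)2 (5 mol %), CO (1 atm), H2O (5 equiv), Et3N, DMF, 50 °C; cold pH 5 buffer wash, kept as the Et3NH+ salt until use
Reagents that add atoms: carbon monoxide, [C-]#[O+]; water, O
Why: In this cyclic carbopalladation with deferred carbonylative termination, zerovalent palladium inserts into the C6–OTf bond, CO uptake at that stage is reversible whereas the 6-exo-dig syn addition of C6–Pd across C7≡C11 is not, and the resulting C11–Pd bond then takes up CO and water, so ring B closes with the carboxyl cis to C6 and C13 cis to C8.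

Step 11
Reactants: 16 octalin dienone acid (4R 8R; C12 carboxyl cis to C6)
Product: 19 C10 acetate of the octalin diene acid (4R 8R 10S; C4 and C13 as SiEt3 ethers), via cerium alkoxide 17 (not isolated), via mixed anhydride 18 (not isolated)
Conditions: MeLi, CeCl3, THF, −78 °C (MeCeCl2, 3.5 equiv); Ac2O, −78 to 0 °C; aq NaHCO3, THF, 0 °C
Reagents that add atoms: methyllithium, C[Li]; cerium trichloride, Cl[Ce](Cl)Cl (cerium groups of 17); acetic anhydride, CC(=O)OC(C)=O
Why: 1,2-Addition of the weakly basic organocerium reagent, after it has turned the acid into an inert carboxylate, avoids enolisation toward C9 and loss of the C8 silyloxy group, A1,3 strain with C13 holds the C8 OTBS group pseudoaxial so that methyl enters C10 from the opposite face and creates the S centre with O10 cis to O8, and the alkoxide is acetylated before work-up.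

Step 12
Reactants: 19 C10 acetate of the octalin diene acid (4R 8R 10S; C4 and C13 as SiEt3 ethers)
Product: 20 4,13-dihydroxy octalin diene acid (C8 OTBS and C10 OAc retained)
Conditions: HF·pyridine, pyridine, THF, 0 °C to rt
Reagents that add atoms: none
Why: Selective fluoride desilylation discriminates by the bulk on silicon, so the primary and the tertiary SiEt3 ethers fall while the hindered secondary TBS ether stays, and the buffered medium is too weakly acidic to ionise the tertiary allylic acetate.

Step 13
Reactants: 20 4,13-dihydroxy octalin diene acid (C8 OTBS and C10 OAc retained)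
Product: 22 1(6)-octalin diene acid with free C4 hydroxyl; C10 and C13 acetates; C8 OTBS, via mixed anhydride 21 (not isolated)
Conditions: Ac2O (2.5 equiv), pyridine, CH2Cl2, 0 °C; then aq NaHCO3, THF, 0 °C
Reagents that add atoms: acetic anhydride, CC(=O)OC(C)=O
Why: Acetylation without a nucleophilic catalyst reaches only the primary allylic C13 hydroxyl, the tertiary C4 hydroxyl is inert under these conditions, and the C12 mixed anhydride reverts to the acid during the bicarbonate stir.

Step 14
Reactants: 22 1(6)-octalin diene acid with free C4 hydroxyl; C10 and C13 acetates; C8 OTBS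
Product: 24 ten-membered 1,4-epoxy hemiketal 6-oxo acid (1S 4R 8R 10S), via C1 hydroperoxide 23 (not isolated)
Conditions: O3/O2, CH2Cl2, Sudan Red 7B, −78 °C; Me2S, −78 °C to rt
Reagents that add atoms: ozone, [O-][O+]=O
Why: Ozone adds across C1=C6 in a 1,3-dipolar cycloaddition, the primary ozonide cycloreverts (Criegee mechanism) to the conjugated C6 ketone and a C1 carbonyl oxide, the C4 hydroxyl intercepts the latter as hydroperoxide 23 in the non-participating solvent, and Me2S removes the outer oxygen. The closest known reactions are the ozonolysis of bicyclo[4.4.0]dec-1(6)-enes to cyclodecane-1,6-diones and the site-selective ozonolysis of the remote double bond of 2,4-dienoic acid derivatives. The ten-membered carbocycle arises not by bond formation but by cutting the bond common to rings A and B, the oxolane closes 5-exo-trig by attack of O4 on C1, and the C12 acid can add reversibly 5-exo-trig to C6 as the hydroxybutenolide tautomer of 24. C1 is the only new stereocentre and C4 dictates it, since a single oxygen atom can link C4 to C1 only if C5 and C10 leave the oxolane on the same face, which is the S arrangement. The step needs site selectivity for C1=C6 over C7=C11, and electronics supply it because the former carries four carbon donors whereas the latter bears the carboxyl group and two allylic C–O bonds, the dye end-point stopping ozone delivery after the first alkene. The opposite sense of cycloreversion would be harmless because a C6 carbonyl oxide would be trapped by the acid and reduced to the same product, and with both carbonyls tied up the transannular aldol condensation of free cyclodecane-1,6-diones has no partner.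

Step 15
Reactants: 24 ten-membered 1,4-epoxy hemiketal 6-oxo acid (1S 4R 8R 10S)
Product: 25 8-O-TBS ether of the target
Conditions: MsCl (1.1 equiv), Et3N (3 equiv), CH2Cl2, −40 to 0 °C
Reagents that add atoms: none
Why: In this dehydrative enol lactonization of a γ-keto acid the carboxylate is activated far faster than the hindered C1 hemiketal hydroxyl can react, the activated acyl group closes 5-exo-trig on the C6 oxygen with loss of the only available α-proton (H5, C7 being fully substituted), and the C5=C6 geometry with C4 cis to C7 is the only one that the oxygen-bridged nine-membered perimeter tolerates.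

Step 16
Reactants: 25 8-O-TBS ether of the target
Product: 26 target CNP0203479.1
Conditions: HF·pyridine, pyridine, THF, 0 °C to rt (polyethylene vessel)
Reagents that add atoms: none
Why: Fluoride desilylation in a weakly acidic medium frees the C8 hydroxyl, the absence of base prevents acetyl migration from O10 to the cis O8, translactonisation to an 8,12-olide and loss of the C13 acetate, and the absence of an alcohol solvent keeps the C1 hemiketal from exchanging.

Compound list
1 | 3-methylcyclohex-2-en-1-one | CC1=CC(=O)CCC1 | starting material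
2 | (S)-3-methyl-3-(pinacolatoboryl)cyclohex-1-en-1-yl pinacol borate (O-boron enolate of the β-boryl ketone) | C[C@@]1(B2OC(C)(C)C(C)(C)O2)CCCC(OB2OC(C)(C)C(C)(C)O2)=C1 | intermediate
3 | (R)-3-hydroxy-3-methylcyclohexan-1-one | O=C1C[C@](C)(O)CCC1 | intermediate
4 | (R)-3-methyl-3-(triethylsilyloxy)cyclohexan-1-one | O=C1C[C@](C)(O[Si](CC)(CC)CC)CCC1 | intermediate
5 | lithium (R)-5-methyl-5-(triethylsilyloxy)cyclohex-1-en-1-olate | [Li]OC1=CCC[C@@](C)(O[Si](CC)(CC)CC)C1 | intermediate
6 | (5R)-2-(1-hydroxyethyl)-5-methyl-5-(triethylsilyloxy)cyclohexan-1-one (epimers at C2 and at the carbinol carbon) | CC(O)C1CC[C@@](C)(O[Si](CC)(CC)CC)CC1=O | intermediate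
7 | (5R)-2-acetyl-5-methyl-5-(triethylsilyloxy)cyclohexan-1-one (drawn as the diketone) | CC(=O)C1CC[C@@](C)(O[Si](CC)(CC)CC)CC1=O | intermediate
8 | (5R)-2-acetyl-5-methyl-5-(triethylsilyloxy)cyclohex-1-en-1-yl trifluoromethanesulfonate | CC(=O)C1=C(OS(=O)(=O)C(F)(F)F)C[C@](C)(O[Si](CC)(CC)CC)CC1 | intermediate
9 | but-2-yne-1,4-diol | OCC#CCO | starting material
10 | 4-(triethylsilyloxy)but-2-yn-1-ol | OCC#CCO[Si](CC)(CC)CC | intermediate
11 | 4-(triethylsilyloxy)but-2-ynal | O=CC#CCO[Si](CC)(CC)CC | intermediate
12 | diisopinocampheylboron enolate of 8 (boryloxy diene, CH2= terminus at C9) | C=C(OB([C@@H]1C[C@@H]2C[C@H]([C@H]1C)C2(C)C)[C@@H]1C[C@@H]2C[C@H]([C@H]1C)C2(C)C)C1=C(OS(=O)(=O)C(F)(F)F)C[C@](C)(O[Si](CC)(CC)CC)CC1 | intermediate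
13 | diisopinocampheylboron aldolate, 8R | O=C(C[C@@H](OB([C@@H]1C[C@@H]2C[C@H]([C@H]1C)C2(C)C)[C@@H]1C[C@@H]2C[C@H]([C@H]1C)C2(C)C)C#CCO[Si](CC)(CC)CC)C1=C(OS(=O)(=O)C(F)(F)F)C[C@](C)(O[Si](CC)(CC)CC)CC1 | intermediate
14 | (5R)-2-[(3R)-3-hydroxy-6-(triethylsilyloxy)hex-4-ynoyl]-5-methyl-5-(triethylsilyloxy)cyclohex-1-en-1-yl triflate | O=C(C[C@@H](O)C#CCO[Si](CC)(CC)CC)C1=C(OS(=O)(=O)C(F)(F)F)C[C@](C)(O[Si](CC)(CC)CC)CC1 | intermediate
15 | 3-O-TBS ether of 14 (4R,8R in germacrane numbering) | O=C(C[C@@H](O[Si](C)(C)C(C)(C)C)C#CCO[Si](CC)(CC)CC)C1=C(OS(=O)(=O)C(F)(F)F)C[C@](C)(O[Si](CC)(CC)CC)CC1 | intermediate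
16 | octalin dienone acid: bicyclo[4.4.0]dec-1(6)-en-10-one with 4R methyl and OSiEt3, 8R OTBS, and a C7=C11 alkylidene bearing CH2OSiEt3 cis to C8 and CO2H cis to C6 | O=C1C[C@@H](O[Si](C)(C)C(C)(C)C)/C(=C(\CO[Si](CC)(CC)CC)C(=O)O)C2=C1CC[C@@](C)(O[Si](CC)(CC)CC)C2 | intermediate
17 | bis(dichlorocerium) salt: 10S tertiary alkoxide and C12 carboxylate | CC[Si](CC)(CC)OC/C(C(=O)O[Ce](Cl)Cl)=C1\[C@H](O[Si](C)(C)C(C)(C)C)C[C@](C)(O[Ce](Cl)Cl)C2=C1C[C@](C)(O[Si](CC)(CC)CC)CC2 | intermediate
18 | C10 acetate carrying the C12 acetic mixed anhydride | CC[Si](CC)(CC)OC/C(C(=O)OC(C)=O)=C1\[C@H](O[Si](C)(C)C(C)(C)C)C[C@](C)(OC(C)=O)C2=C1C[C@](C)(O[Si](CC)(CC)CC)CC2 | intermediate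
19 | (4R,8R,10S)-10-acetoxy-10-methyl octalin diene acid, C4 and C13 as SiEt3 ethers, C8 as TBS ether | CC[Si](CC)(CC)OC/C(C(=O)O)=C1\[C@H](O[Si](C)(C)C(C)(C)C)C[C@](C)(OC(C)=O)C2=C1C[C@](C)(O[Si](CC)(CC)CC)CC2 | intermediate
20 | (4R,8R,10S)-4,13-dihydroxy-10-acetoxy octalin diene acid, C8 as TBS ether | OC/C(C(=O)O)=C1\[C@H](O[Si](C)(C)C(C)(C)C)C[C@](C)(OC(C)=O)C2=C1C[C@](C)(O)CC2 | intermediate
21 | 10,13-diacetate carrying the C12 acetic mixed anhydride | CC(=O)OC/C(C(=O)OC(C)=O)=C1\[C@H](O[Si](C)(C)C(C)(C)C)C[C@](C)(OC(C)=O)C2=C1C[C@](C)(O)CC2 | intermediate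
22 | (4R,8R,10S)-1(6)-octalin diene acid: free C4 hydroxyl, C10 and C13 acetates, C8 OTBS, carboxyl cis to C6 | CC(=O)OC/C(C(=O)O)=C1\[C@H](O[Si](C)(C)C(C)(C)C)C[C@](C)(OC(C)=O)C2=C1C[C@](C)(O)CC2 | intermediate
23 | 1-hydroperoxy-1,4-epoxy-6-oxo acid of the ten-membered ring (C1 arranged as in 24) | CC(=O)OC/C(C(=O)O)=C1\[C@H](O[Si](C)(C)C(C)(C)C)C[C@](C)(OC(C)=O)[C@]2(OO)CC[C@@](C)(O2)CC1=O | intermediate
24 | (1S,4R,8R,10S)-1,4-epoxy-1-hydroxy-6-oxo acid of the ten-membered ring (open form of its 6-hydroxybutenolide tautomer) | CC(=O)OC/C(C(=O)O)=C1\[C@H](O[Si](C)(C)C(C)(C)C)C[C@](C)(OC(C)=O)[C@]2(O)CC[C@@](C)(O2)CC1=O | intermediate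
25 | 8-O-TBS ether of the target (5-en-6,12-olide closed) | CC(=O)OCC1=C2/C(=C\[C@@]3(C)CC[C@](O)(O3)[C@@](C)(OC(C)=O)C[C@H]2O[Si](C)(C)C(C)(C)C)OC1=O | intermediate
26 | CNP0203479.1, (1S,4R,8R,10S)-10,13-diacetoxy-1,4-epoxy-1,8-dihydroxygermacra-5,7(11)-dien-12,6-olide | CC(=O)OCC1=C2/C(=C\[C@@]3(C)CC[C@](O)(O3)[C@@](C)(OC(C)=O)C[C@H]2O)OC1=O | target

Total step count: 16
Longest linear sequence: 14 (steps 1 to 5 and 8 to 16)

Steps most likely to fail

1. Step 10.
- What may go wrong: CO and water may capture the C6 alkenylpalladium species before ring closure. The amine may expel the C8 silyloxy group from the β-silyloxy ketone, which would lead on to aromatisation of ring B. The liberated carboxyl may also close conjugatively on C6 of the dienone during acidic handling.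
- Fallback: ring closure is separated from carbonylation. From 15, cyclisation with anion capture in the absence of CO (Pd(PPh3)4, (Me3Sn)2, LiCl, dioxane, 60 °C) should give the alkenylstannane F1. Iododestannylation with I2 in CH2Cl2 at 0 °C, with retention of geometry, should give the alkenyl iodide F2. Hydroxycarbonylation of F2 (PdCl2(PPh3)2, CO, H2O, Et3N, DMF, rt) has no competing cyclisation left and comes back to the route at 16.

2. Step 11.
- What may go wrong: enolisation toward C9 may expel silyloxide, and methyl may attack the wrong face. The TBS group may migrate from O8 to the cis C10 alkoxide before the anhydride arrives. Acylation of the crowded alkoxide may also be sluggish.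
- Fallback: C–C bond formation is uncoupled from acylation, so that no alkoxide ever meets the silyl ether for long. From 16, the MeCeCl2 addition is quenched at −78 °C with aqueous NH4Cl to give the tertiary alcohol F3. The C10 epimers can be separated at this stage. The neutral alcohol is then acetylated by acyl-transfer catalysis (Ac2O, Et3N, 4-pyrrolidinopyridine, CH2Cl2, rt) through 18, and the bicarbonate work-up returns it to the route at 19.

3. Step 14.
- What may go wrong: ozone may not discriminate well enough within the conjugated diene. It may transfer a single oxygen atom to the hindered tetrasubstituted bond instead of cleaving it. The released carbonyl groups may condense across the ring before they are masked.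
- Fallback: singlet oxygen, a more discriminating electrophile, replaces ozone. From 22, a Schenck ene reaction (O2, tetraphenylporphyrin, visible light, CH2Cl2, −20 °C) should place the hydroperoxy group on C1 with abstraction of H5, which keeps the diene conjugated, and give the allylic hydroperoxide F4. Hock cleavage with catalytic CF3CO2H in CH2Cl2 at −20 to 0 °C moves vinylic C6 from C1 to oxygen, after which the C4 hydroxyl and the released water add. This breaks the same C1–C6 bond and comes back to the route at 24.

Further compounds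
F1 | step 10 | C11 trimethylstannyl octalin dienone (SnMe3 cis to C6, CH2OSiEt3 cis to C8; 4R,8R) | O=C1C[C@@H](O[Si](C)(C)C(C)(C)C)/C(=C(\CO[Si](CC)(CC)CC)[Sn](C)(C)C)C2=C1CC[C@@](C)(O[Si](CC)(CC)CC)C2
F2 | step 10 | C11 iodo octalin dienone (iodine cis to C6; 4R,8R) | O=C1C[C@@H](O[Si](C)(C)C(C)(C)C)/C(=C(\CO[Si](CC)(CC)CC)I)C2=C1CC[C@@](C)(O[Si](CC)(CC)CC)C2
F3 | step 11 | (4R,8R,10S)-10-hydroxy-10-methyl octalin diene acid, C4 and C13 as SiEt3 ethers, C8 as TBS ether | CC[Si](CC)(CC)OC/C(C(=O)O)=C1\[C@H](O[Si](C)(C)C(C)(C)C)C[C@](C)(O)C2=C1C[C@](C)(O[Si](CC)(CC)CC)CC2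
F4 | step 14 | 1-hydroperoxy-5,7(11)-diene acid (ene product of 22; configuration at C1 left open because it is lost in the cleavage) | CC(=O)OC/C(C(=O)O)=C1\[C@H](O[Si](C)(C)C(C)(C)C)C[C@](C)(OC(C)=O)C2(OO)CC[C@@](C)(O)C=C12
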